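Two questions stand on this flask: an order at the start of the reaction and a yield in the autumn run at 97 min.

| setting | noon | dawn | autumn |
|---|---|---|---|
| starting material | 0.500 M | 0.750 M | 1.20 M |
| partner | 0.500 M | 0.500 M | 0.500 M |
| catalyst | 0.0250 M | 0.0250 M | 0.0250 M |
| time |  |  | 97 min |

| noon run: time / min | noon run: [target] / M | dawn run: time / min | dawn run: [target] / M |
|---|---|---|---|
| 3.5 | 0.017 | 3.5 | 0.020 |
| 11 | 0.066 | 11 | 0.063 |
| 20 | 0.077 | 20 | 0.080 |
| 32 | 0.089 | 32 | 0.095 |
| 46 | 0.104 | 46 | 0.111 |
| 61 | 0.112 | 61 | 0.107 |
| 78 | 0.118 | 78 | 0.122 |
| 97 | 0.127 | 97 | 0.125 |

(each reading ± 0.005 M)

1. apparent order in [starting material] of the starting rate, round the charge of the noon run (the rate where two percent of its starting material have turned into target) (one fixed amount of target, the same in the runs compared)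
2. target in the autumn run at 97 min, as a share of the starting material charged

- Overall: starting material + partner -> target, with catalyst as catalyst.
- Constant volume, constant temperature.
- Bound and free are read together.
- An order is taken over about fifteen percent of the charge, up and down.

I answer both with one reckoning in logarithms. I take the logarithm of the ratio of two readings made at one time and divide it by the logarithm of the ratio of the charges of starting material. At 97 min this gives −0.0391, give or take 0.138 from the scatter. I call this log-log slope the charge exponent.

I take the settings in turn. For starting material, a c(target) in proportion to the charge has an exponent of 1, so by hand the step from the noon run to the dawn run would multiply c(target) by 1.50. The readings at 97 min give a ratio of 0.984. For time, the autumn question falls at 97 min, where both runs have a reading, so I need no stretching. Partner and catalyst stand at 0.500 M and 0.0250 M in the noon, dawn and autumn runs alike, so I carry them unchanged.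

The step from the dawn run to the autumn run multiplies the charge by 1.60. Raised to the exponent, that puts c(target) in the autumn run at 0.123 M, which is 10.2% of its charge. For the order I use the 3.5 min pair, the one nearest the small fixed amount of target. It gives 0.401, though the scatter allows 0.952 either way.

The forecast says 0.1 and 10.8%, holding that “the order in starting material is near zero”. My order is higher than its order, and my share is lower than its share.

    catalyst + starting material ⇌ catalyst-substrate complex, settled at all times (1.990 M⁻¹)
    catalyst + partner ⇌ catalyst-reagent complex, settled at all times (2.200 M⁻¹)
    catalyst-substrate complex + catalyst-reagent complex → target + 2 catalyst (102.0 M⁻¹ min⁻¹)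
    2 partner → lost reagent (0.2268 M⁻¹ min⁻¹)

The flask gives an order of 0.35 and 9.96% for the autumn run. The rate of the dawn run over that of the noon run, both taken where the same fixed amount of target has been made, is 1.1. The charge exponent, read from the noon and dawn runs at 97 min and applied to the dawn reading, put c(target) in the autumn run at 0.123 M. The autumn run holds 0.120 M at 97 min, lower by 0.00300 M, which is less than the scatter of 0.005 M.

(The runs were computed with constants of no real substance; the scatter is artificial.)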